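(Readings and results are simulated for substances that don't exist, and the scatter is random.)

How does the ratio of other capture product to target move in a flask holding 21 mM of solid substrate, and which product leads at the end?

- violet: solid substrate 10 mM; first nucleophile 0.70 equiv; second nucleophile 0.60 equiv; run made earlier
- flask: solid substrate 21 mM; first nucleophile 0.700 equiv; second nucleophile 0.600 equiv; time 6.0 min

violet run (percent of the solid substrate charged)

| time / s | other capture product / % | target / % | solid substrate / % |
|---|---|---|---|
| 12.0 | 5.9 | 17.2 | 65.2 |
| 25.0 | 17.5 | 40.0 | 26.5 |
| 40.0 | 34.6 | 61.4 | 1.3 |
| 50.0 | 36.8 | 62.1 | 0 |
| 60.0 | 35.9 | 62.8 | 0 |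
| 80.0 | 36.0 | 62.5 | 0.2 |

(readings scatter by 0.5 percentage points)

- given per volume of solution although it is solid: solid substrate
- at the start none of the solid substrate is in solution

1. ratio of other capture product to target at 5.0 s
2. ratio of other capture product to target at 40 s
3. ratio of other capture product to target at 6.0 min
4. which of other capture product and target there is more of at 6.0 min

In the violet run target reaches 62.5% of the charge, more than the 0.60 equiv of second nucleophile, so we let target take the first nucleophile and other capture product the second. Yet the ratio reads 0.343 at 12.0 s and 0.576 at 80.0 s, as if one competition had two outcomes.

It need not. If each nucleophile is taken in proportion to what is left of it, the ratio of the logarithms of the fractions left stays constant. This selectivity factor reads 2.46 at 25.0 s and 2.44 at 80.0 s, and we call it S. The first nucleophile is taken faster than the second and so thins out first, and the ratio climbs.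

For the flask, we assume S holds and each dissolved substrate is captured once. The ratio then starts near 0.352. For the end, we suppose the first nucleophile is used up, which leaves 0.500 of the second. S then returns 0.185 of the first, and the balance gives 0.285 of the second. Going round again from the mean, 0.392, gives 0.102 and 0.381, so we expect an end ratio of 0.591, which is less than one and puts target ahead, and at 40 s we expect a ratio between the starting and the end value.

The forecast gives 0.355, 0.43 and 0.575 with target ahead, holding that “with equal equivalents, the result matches violet”, and its last ratio lies a little below ours. The flask gives 0.331, 0.429 and 0.692, with target ahead at 55.1% against 38.1%.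

    first nucleophile + target → over-reaction product (k = 0.340 M⁻¹ s⁻¹)
    second nucleophile + intermediate → other capture product (k = 250 M⁻¹ s⁻¹)
    starting material → intermediate (k = 0.230 s⁻¹)
    first nucleophile + intermediate → target (k = 660 M⁻¹ s⁻¹)
    solid substrate ⇌ starting material, rate k5*(cs5 - [starting material]) while solid is left; crystals form when [starting material] > cs5 (solubility = 15.0 mM, k = 0.0210 s⁻¹)

At 0.673 min the flask makes target 11.5 times faster than it uses it up, and at 6.00 min it holds 6.79% of over-reaction product. With 36% of the second nucleophile left in the flask, S puts the first nucleophile at 8.56% of its charge, and the flask holds less than that, 1.9%. In the neighbour flask with 5.2 mM of solid substrate, the same reckoning from 40% of the second nucleophile gives 10.4% against 5.9% standing, with 2.19% of over-reaction product and an end ratio of 0.590.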